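**Assumptions (one line each)**
- Locants use diarylheptanoid numbering: C1/C2 = ArCH2CH2, C3 = carbinol, C5=C6 = alkene, C7 = diarylmethine. From the SMILES the target is (3S,7R) with both alkenes E.
- The Ipc2BCl antipode that gives re-face attack in step 4 is taken to be (−)-Ipc2BCl; this is from memory, so confirm C3 of compound 6 by Mosher ester and switch antipode if needed.

**Retrosynthetic overview**
1. Final operations: acid removal of MOM/TBS groups, and the chalcone C=C by Claisen–Schmidt condensation of the A-ring acetyl with 4-(methoxymethoxy)benzaldehyde.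
2. Key disconnection: the C3'–C7 bond and the C7 stereocentre come from an aromatic Claisen rearrangement of a chiral 2'-O-allyl aryl ether. The acetyl group blocks the other ortho position, and chirality is transferred from C5(O) to C7.
3. The aryl ether comes from Mitsunobu inversion between the chelated 2-OH of 4-O-MOM-2,4-dihydroxy-6-methoxyacetophenone and a (3S,5S)-allylic alcohol.
4. The allylic alcohol comes from CBS reduction (sets C5) of an enone made by an Ipc2BCl aldol (sets C3) between 4-pivaloyloxybenzalacetone and 3-[4-(methoxymethoxy)phenyl]propanal.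
5. No ring is formed; all four benzene rings are purchased.

**Route**

Step 1
Reactants: 1 methyl 3-(4-hydroxyphenyl)propanoate
Product: 2 methyl 3-[4-(methoxymethoxy)phenyl]propanoate
Conditions: MOMCl, i-Pr2NEt, CH2Cl2, 0 °C→rt
Reagents that add atoms: chloromethyl methyl ether (MOMCl), COCCl
Why: Phenol O-alkylation gives an acetal that survives hydride, boron enolate, Mitsunobu, heat and KOH, and is removed by acid at the end.

Step 2
Reactants: 2 methyl 3-[4-(methoxymethoxy)phenyl]propanoate
Product: 3 3-[4-(methoxymethoxy)phenyl]propanal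
Conditions: DIBAL-H (1.05 equiv), CH2Cl2, −78 °C; Rochelle salt work-up
Reagents that add atoms: none
Why: DIBAL partial reduction stops at the aluminium hemiacetal at −78 °C, which releases the aldehyde only on work-up.

Step 3
Reactants: 4 (E)-4-(4-hydroxyphenyl)but-3-en-2-one
Product: 5 4-[(E)-3-oxobut-1-en-1-yl]phenyl pivalate
Conditions: PivCl, Et3N, DMAP (cat.), CH2Cl2, 0 °C→rt
Reagents that add atoms: pivaloyl chloride, CC(C)(C)C(=O)Cl
Why: O-acylation protects the phenol and makes this ring electron-poor, so the later allylic C–O bond does not ionise in steps 8 and 9; the ester is cleaved for free in step 10.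

Step 4
Reactants: 5 4-[(E)-3-oxobut-1-en-1-yl]phenyl pivalate; 3 3-[4-(methoxymethoxy)phenyl]propanal
Product: 6 4-[(1E,5S)-5-hydroxy-7-[4-(methoxymethoxy)phenyl]-3-oxohept-1-en-1-yl]phenyl pivalate
Conditions: (−)-Ipc2BCl, Et3N, Et2O, 0 °C; then 3, −78→−20 °C; MeOH/pH 7 buffer/H2O2, 0 °C
Reagents that add atoms: none
Why: Paterson asymmetric boron aldol of the methyl-ketone enolate sets C3 as S, typically about 70–80% ee for methyl ketones; the minor enantiomer becomes a separable diastereomer after step 6.

Step 5
Reactants: 6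
Product: 7 4-[(1E,5S)-5-[(tert-butyldimethylsilyl)oxy]-7-[4-(methoxymethoxy)phenyl]-3-oxohept-1-en-1-yl]phenyl pivalate
Conditions: TBSOTf, 2,6-lutidine, CH2Cl2, −78 °C
Reagents that add atoms: TBSOTf, CC(C)(C)[Si](C)(C)OS(=O)(=O)C(F)(F)F
Why: Low-temperature silylation with a hindered base avoids retro-aldol or elimination and differentiates O3 from the O5 hydroxyl made next.

Step 6
Reactants: 7
Product: 8 4-[(1E,3S,5S)-5-[(tert-butyldimethylsilyl)oxy]-3-hydroxy-7-[4-(methoxymethoxy)phenyl]hept-1-en-1-yl]phenyl pivalate (heptanoid 3S,5S, syn)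
Conditions: (R)-Me-CBS (0.5 equiv), catecholborane, PhMe, −78 °C; chromatography to remove the 3,5-anti isomer
Reagents that add atoms: none
Why: Corey–Bakshi–Shibata 1,2-reduction with the styryl group as the large substituent gives the (5S)-allylic alcohol under reagent control, and removing the anti diastereomer upgrades the ee.

Step 7
Reactants: 9 1-(2,4-dihydroxy-6-methoxyphenyl)ethanone
Product: 10 1-[2-hydroxy-6-methoxy-4-(methoxymethoxy)phenyl]ethanone
Conditions: MOMCl (1.05 equiv), K2CO3, acetone, rt
Reagents that add atoms: chloromethyl methyl ether (MOMCl), COCCl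
Why: The 4-OH (para to acetyl, not hydrogen-bonded) is far more acidic and nucleophilic than the chelated 2-OH, so mono-alkylation is selective.

Step 8
Reactants: 8 allylic alcohol; 10 phenol
Product: 11 4-[(1E,3R,5S)-3-[2-acetyl-3-methoxy-5-(methoxymethoxy)phenoxy]-5-[(tert-butyldimethylsilyl)oxy]-7-[4-(methoxymethoxy)phenyl]hept-1-en-1-yl]phenyl pivalate (heptanoid 3S,5R)
Conditions: PPh3, DIAD, PhMe, 0 °C→rt
Reagents that add atoms: none
Why: Mitsunobu etherification is an SN2 displacement at the allylic carbon with inversion (5S→5R); the chelated OH is the only free acidic site and the pivalate suppresses ionisation.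

Step 9
Reactants: 11
Product: 12 4-[(1R,2E,5S)-1-[3-acetyl-2-hydroxy-4-methoxy-6-(methoxymethoxy)phenyl]-5-[(tert-butyldimethylsilyl)oxy]-7-[4-(methoxymethoxy)phenyl]hept-2-en-1-yl]phenyl pivalate (heptanoid 3S,7R)
Conditions: PhNEt2, 160 °C, sealed tube; chromatography
Reagents that add atoms: none
Why: Aromatic Claisen [3,3] rearrangement can only reach C3' because the acetyl blocks the other ortho carbon; the suprafacial shift with the C5 substituent pseudo-equatorial converts 5R into 7R with an E C5=C6 alkene, and the amine solvent speeds dienone-to-phenol tautomerisation.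

Step 10
Reactants: 12; 13 4-(methoxymethoxy)benzaldehyde (3 equiv)
Product: 14 (2E)-1-{3-[(1R,2E,5S)-5-[(tert-butyldimethylsilyl)oxy]-1-(4-hydroxyphenyl)-7-[4-(methoxymethoxy)phenyl]hept-2-en-1-yl]-2-hydroxy-6-methoxy-4-(methoxymethoxy)phenyl}-3-[4-(methoxymethoxy)phenyl]prop-2-en-1-one
Conditions: KOH (50% aq), EtOH, rt, 24–48 h; cold AcOH to pH 6
Reagents that add atoms: none
Why: Claisen–Schmidt aldol condensation with E1cB dehydration gives the E-chalcone and hydroxide also cleaves the aryl pivalate; the C7–H (pKa about 30) and the alkyl TBS ether are untouched.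

Step 11
Reactants: 14
Product: 15 epicalyxin B, (2E)-1-{2,4-dihydroxy-3-[(1R,2E,5S)-5-hydroxy-1,7-bis(4-hydroxyphenyl)hept-2-en-1-yl]-6-methoxyphenyl}-3-(4-hydroxyphenyl)prop-2-en-1-one
Conditions: 3 M HCl (aq), MeOH/THF, rt (→40 °C), monitored; NaHCO3 quench
Reagents that add atoms: none
Why: Acid-catalysed acetal hydrolysis and desilylation removes three MOM ethers and the TBS group without touching either stereocentre; mild acid limits chalcone-to-flavanone cyclisation.

**Compound list**

1 | methyl 3-(4-hydroxyphenyl)propanoate | COC(=O)CCc1ccc(O)cc1 | starting material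
2 | methyl 3-[4-(methoxymethoxy)phenyl]propanoate | COC(=O)CCc1ccc(OCOC)cc1 | intermediate
3 | 3-[4-(methoxymethoxy)phenyl]propanal | O=CCCc1ccc(OCOC)cc1 | intermediate
4 | (E)-4-(4-hydroxyphenyl)but-3-en-2-one | CC(=O)/C=C/c1ccc(O)cc1 | starting material
5 | 4-[(E)-3-oxobut-1-en-1-yl]phenyl pivalate | CC(=O)/C=C/c1ccc(OC(=O)C(C)(C)C)cc1 | intermediate
6 | (S)-aldol adduct, β-hydroxy enone | CC(C)(C)C(=O)Oc1ccc(/C=C/C(=O)C[C@@H](O)CCc2ccc(OCOC)cc2)cc1 | intermediate
7 | TBS ether of 6 | CC(C)(C)C(=O)Oc1ccc(/C=C/C(=O)C[C@@H](O[Si](C)(C)C(C)(C)C)CCc2ccc(OCOC)cc2)cc1 | intermediate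
8 | (3S,5S)-allylic alcohol | CC(C)(C)C(=O)Oc1ccc(/C=C/[C@@H](O)C[C@@H](O[Si](C)(C)C(C)(C)C)CCc2ccc(OCOC)cc2)cc1 | intermediate
9 | 1-(2,4-dihydroxy-6-methoxyphenyl)ethanone | COc1cc(O)cc(O)c1C(C)=O | starting material
10 | 1-[2-hydroxy-6-methoxy-4-(methoxymethoxy)phenyl]ethanone | COCOc1cc(O)c(C(C)=O)c(OC)c1 | intermediate
11 | (3S,5R)-aryl allyl ether | CC(C)(C)C(=O)Oc1ccc(/C=C/[C@H](Oc2cc(OCOC)cc(OC)c2C(C)=O)C[C@@H](O[Si](C)(C)C(C)(C)C)CCc3ccc(OCOC)cc3)cc1 | intermediate
12 | (3S,7R)-Claisen product, C3'-alkylated acetophenone | COc1cc(OCOC)c([C@H](/C=C/C[C@@H](O[Si](C)(C)C(C)(C)C)CCc2ccc(OCOC)cc2)c2ccc(OC(=O)C(C)(C)C)cc2)c(O)c1C(C)=O | intermediate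
13 | 4-(methoxymethoxy)benzaldehyde | COCOc1ccc(C=O)cc1 | starting material
14 | protected chalcone (three MOM, one TBS) | COc1cc(OCOC)c([C@H](/C=C/C[C@@H](O[Si](C)(C)C(C)(C)C)CCc2ccc(OCOC)cc2)c2ccc(O)cc2)c(O)c1C(=O)/C=C/c1ccc(OCOC)cc1 | intermediate
15 | epicalyxin B | COc1cc(O)c([C@H](/C=C/C[C@@H](O)CCc2ccc(O)cc2)c2ccc(O)cc2)c(O)c1C(=O)/C=C/c1ccc(O)cc1 | target

**Totals**
- Total steps: 11
- Longest linear sequence: 9 steps (1, 2, 4, 5, 6, 8, 9, 10, 11)

**Three steps most likely to fail, with fallbacks**
- **Step 8 (Mitsunobu).** The chelated phenol is weakly acidic and the secondary allylic alcohol is hindered, so SN2′ attack, elimination to the diene or partial racemisation are possible. Fallback: form the ether by SNAr with retention. Make the C5 epimer of 8 with (S)-Me-CBS and react its potassium alkoxide with 2'-fluoro-6'-methoxy-4'-(methoxymethoxy)acetophenone, then continue with the same Claisen step.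
- **Step 9 (Claisen).** The ortho dienone could undergo Cope migration to C5' (para product), an ionic [1,3] shift could occur, or some Z/7S isomer could form. Fallback: make the C7–aryl bond intermolecularly. Convert 8 to its picolinate and displace it anti-SN2′ with the arylcopper from ortho-lithiated 1,3-bis(methoxymethoxy)-5-methoxybenzene (5S gives 7R). Then install the acetyl by NIS iodination and Stille coupling with tributyl(1-ethoxyvinyl)tin, and hydrolyse.
- **Step 4 (Ipc2BCl aldol).** Methyl-ketone boron aldols give only modest ee, and the facial sense must be verified. Fallback: set C3 by Brown allylation of 3 with (+)-Ipc2B-allyl (from (−)-α-pinene; gives the S alcohol). Then TBS protection, ozonolysis, addition of the (E)-2-(4-pivaloyloxyphenyl)vinyl metal, oxidation to enone 7, and rejoin at step 6.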